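**Plan**

1. The target, 2,4-dibromo-6-(2,3,5-tribromo-6-methoxyphenoxy)phenol, has no stereocentre and no stereogenic double bond, so no stereocontrol is needed; ring B is numbered C1' (ether carbon), C2' (H), C3' (Br), C4' (H), C5' (Br), C6' (OH).
2. The retrosynthesis first cuts C3'–Br (back to C3'–NO2, Sandmeyer) and C5'–Br (bromination ortho to the hydroxyl).
3. Enabling feature: in ring B, C3' is para to the hydroxyl carbon C6' and sits between the two CH carbons C2' and C4'; cutting C2'–C3' and C3'–C4' therefore leaves a 3-aryloxy-4-pyrone whose ring oxygen stands where C3' will be and whose carbonyl carbon is C6', plus nitromethane as the C3' donor.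
4. The pyrone is cut at C1'–C2', C4'–C5' and its ring C–O bond into an aryloxyacetone and two carbons from DMF dimethyl acetal; the ArO–CH2 bond goes back to a phenol and chloroacetone.
5. Ring A comes from 2-methoxy-4-nitrophenol: the nitro group blocks the position para to oxygen, then as NH2 directs two bromines to its ortho positions and is removed by deamination.
6. Forward order: ring A substitution on the acetonyl ether, then the pyrone ring, then ring B by exchange of the pyrone oxygen for carbon, then the two remaining ring B bromines.

Key step: step 8

Remark: the pyrone is carried through the ring transformation without bromine, because a 3-bromo-4-pyrone is an α-bromo enone that a nitronate can turn into a nitrocyclopropane after conjugate addition; the C5' bromine is placed afterwards, ortho to the new hydroxyl.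

Assumption: the first condensation of the aryloxyacetone with the amide acetal is taken to occur at the OCH2 carbon, and the first bromination of the aniline at the position para to the methoxy group; the opposite orders converge on the same products. Double-bond geometries given for open-chain intermediates are the expected ones and are lost on ring closure.

**Route**

Step 1
Reactants: 1 2-methoxy-4-nitrophenol
Product: 2 2-bromo-6-methoxy-4-nitrophenol
Conditions: Br2 (1.05 equiv), AcOH, 20 °C
Reagents that add atoms: bromine, BrBr
Why: Electrophilic aromatic bromination should go to the one CH carbon that is ortho to the hydroxyl and meta to the nitro group, since the para position is blocked and the other two CH carbons are ortho to the nitro group.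

Step 2
Reactants: 2 2-bromo-6-methoxy-4-nitrophenol; 3 chloroacetone
Product: 4 1-(2-bromo-6-methoxy-4-nitrophenoxy)propan-2-one
Conditions: K2CO3, DMF, 60 °C
Reagents that add atoms: none
Why: Williamson ether synthesis by SN2 displacement of chloride from the activated α-chloro ketone; the acetonyl group then serves both as the oxygen protecting group during the aniline chemistry and as the source of C1', C6' and C5' of ring B.

Step 3
Reactants: 4 1-(2-bromo-6-methoxy-4-nitrophenoxy)propan-2-one
Product: 5 1-(4-amino-2-bromo-6-methoxyphenoxy)propan-2-one
Conditions: Fe powder, NH4Cl, EtOH/H2O, 75 °C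
Reagents that add atoms: none
Why: Near-neutral iron reduction of an aromatic nitro group (Béchamp type) should leave the aryl bromide and the ketone untouched; the aniline is used at once in step 4.

Step 4
Reactants: 5 1-(4-amino-2-bromo-6-methoxyphenoxy)propan-2-one
Product: 7 1-(4-amino-2,3,5-tribromo-6-methoxyphenoxy)propan-2-one, via 1-(4-amino-2,3-dibromo-6-methoxyphenoxy)propan-2-one 6 (not isolated)
Conditions: NBS (2.05 equiv), MeCN, 0 °C to 20 °C
Reagents that add atoms: N-bromosuccinimide, O=C1CCC(=O)N1Br
Why: Electrophilic aromatic bromination directed by the free amino group to its two ortho positions, the only ring CH carbons left, as in the dibromination of 4-alkoxyanilines; with the phenol oxygen alkylated no quinone imine can form, and without acid the ketone α-carbons should not compete.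

Step 5
Reactants: 7 1-(4-amino-2,3,5-tribromo-6-methoxyphenoxy)propan-2-one
Product: 9 1-(2,3,5-tribromo-6-methoxyphenoxy)propan-2-one, via 2,3,6-tribromo-5-methoxy-4-(2-oxopropoxy)benzenediazonium hydrogen sulfate 8 (not isolated)
Conditions: NaNO2, H2SO4/AcOH, 0–5 °C; then 50% aq H3PO2, 0 °C to 20 °C
Reagents that add atoms: none
Why: Diazotisation followed by hypophosphorous acid reduction (hydrodediazoniation) is the standard removal of an amino group flanked by two bromines, as in the conversion of 2,4,6-tribromoaniline into 1,3,5-tribromobenzene; the amine should be nitrosated much faster than the ketone enolises at 0 °C.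

Step 6
Reactants: 9 1-(2,3,5-tribromo-6-methoxyphenoxy)propan-2-one; 10 N,N-dimethylformamide dimethyl acetal
Product: 12 (1Z,4E)-1,5-bis(dimethylamino)-2-(2,3,5-tribromo-6-methoxyphenoxy)penta-1,4-dien-3-one, via (3Z)-4-(dimethylamino)-3-(2,3,5-tribromo-6-methoxyphenoxy)but-3-en-2-one 11 (not isolated)
Conditions: 10 (6 equiv), neat, 110 °C, MeOH distilled off
Reagents that add atoms: none
Why: Double aminomethylenation of a ketone at both α-carbons with an amide acetal (enaminone formation), first at the more acidic aryloxy-substituted methylene and then at the acetyl methyl, is the known entry to 1,5-bis(dimethylamino)penta-1,4-dien-3-ones used for 4-pyridones and 4-pyrones.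

Step 7
Reactants: 12 (1Z,4E)-1,5-bis(dimethylamino)-2-(2,3,5-tribromo-6-methoxyphenoxy)penta-1,4-dien-3-one
Product: 14 3-(2,3,5-tribromo-6-methoxyphenoxy)-4H-pyran-4-one, via (1Z,4Z)-1-(dimethylamino)-5-hydroxy-2-(2,3,5-tribromo-6-methoxyphenoxy)penta-1,4-dien-3-one 13 (not isolated)
Conditions: 2 M aq HCl, THF, 60 °C
Reagents that add atoms: water, O
Why: Acid hydrolysis of one enaminone terminus to the hydroxymethylene ketone, addition of the enol oxygen to the other protonated enaminone and loss of dimethylamine (addition–elimination cyclocondensation) is the standard closure of such bis-enaminones to 4-pyrones, which are stable to aqueous acid.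

Step 8
Reactants: 14 3-(2,3,5-tribromo-6-methoxyphenoxy)-4H-pyran-4-one; 15 nitromethane
Product: 17 4-nitro-2-(2,3,5-tribromo-6-methoxyphenoxy)phenol, via (1E,4Z)-1-hydroxy-6-nitro-2-(2,3,5-tribromo-6-methoxyphenoxy)hexa-1,4-dien-3-one 16 (not isolated)
Conditions: 15 (2 equiv), KOC(CH3)3 (3 equiv), t-BuOH/THF, 20 °C to 70 °C; then aq HCl
Reagents that add atoms: none
Why: The potassium nitronate of 15 should add in conjugate fashion to C6 of the pyrone, the CH carbon next to the ring oxygen and remote from the aryloxy group, and E1cB expulsion of the ring oxygen as the enolate of a 3-oxo aldehyde opens the ring to 16 (present as its potassium salt); attack at C2 would lead to the same product. A second deprotonation at the nitro-bearing carbon lets it add to the aldehyde carbon in an intramolecular nitro-aldol (Henry) reaction, a 6-exo-trig closure that forms ring B, and loss of water with tautomerisation gives the 4-nitrophenolate, so the nitromethane carbon becomes C3' and C3'–C4' and C2'–C3' are made in that order. The closest known reaction type is the conversion of 4-pyrones such as 2,6-dimethyl-4-pyrone, and of pyrylium salts, into 4-nitrophenols and nitroarenes with nitromethane and an alkoxide base. No stereocentre is formed. The step needs chemoselective attack at the two CH carbons flanking the ring oxygen and not at the carbonyl, the aryl ether or the aryl bromides, which is secured by these carbons being unhindered β-positions of a doubly vinylogous ester and by the absence of any α-halo enone. Irreversible formation of the aromatic nitrophenolate should drive the sequence forward.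

Step 9
Reactants: 17 4-nitro-2-(2,3,5-tribromo-6-methoxyphenoxy)phenol
Product: 18 2-bromo-4-nitro-6-(2,3,5-tribromo-6-methoxyphenoxy)phenol
Conditions: Br2 (1.05 equiv), AcOH, 20 °C
Reagents that add atoms: bromine, BrBr
Why: Electrophilic aromatic bromination of a 4-nitrophenol goes ortho to the hydroxyl, here C5', the one ring B carbon meta to the nitro group, exactly as in step 1; the lone CH of ring A lies between two bromines on a deactivated ring and should not react.

Step 10
Reactants: 18 2-bromo-4-nitro-6-(2,3,5-tribromo-6-methoxyphenoxy)phenol
Product: 19 4-amino-2-bromo-6-(2,3,5-tribromo-6-methoxyphenoxy)phenol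
Conditions: Fe powder, NH4Cl, EtOH/H2O, 75 °C, under N2
Reagents that add atoms: none
Why: The same near-neutral iron reduction of a nitro group as in step 3 should spare the four aryl bromides and the diaryl ether; the air-sensitive aminophenol is taken on directly.

Step 11
Reactants: 19 4-amino-2-bromo-6-(2,3,5-tribromo-6-methoxyphenoxy)phenol
Product: 21 2,4-dibromo-6-(2,3,5-tribromo-6-methoxyphenoxy)phenol, via 3-bromo-4-hydroxy-5-(2,3,5-tribromo-6-methoxyphenoxy)benzenediazonium bromide 20 (not isolated)
Conditions: NaNO2, 48% aq HBr, AcOH, 0 °C; then CuBr (0.5 equiv), 48% aq HBr, 0 °C to 70 °C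
Reagents that add atoms: hydrogen bromide, Br
Why: Sandmeyer reaction, in which the diazonium ion is formed in strongly acidic medium so that the para hydroxyl stays protonated and CuBr mediates loss of N2 and bromine transfer to C3' by electron transfer, as in the conversion of 4-aminophenols into 4-halophenols.

**Compound list**

1 | 2-methoxy-4-nitrophenol | COc1cc([N+](=O)[O-])ccc1O | starting material
2 | 2-bromo-6-methoxy-4-nitrophenol | COc1cc([N+](=O)[O-])cc(Br)c1O | intermediate
3 | chloroacetone | CC(=O)CCl | starting material
4 | 1-(2-bromo-6-methoxy-4-nitrophenoxy)propan-2-one | CC(=O)COc1c(OC)cc([N+](=O)[O-])cc1Br | intermediate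
5 | 1-(4-amino-2-bromo-6-methoxyphenoxy)propan-2-one | CC(=O)COc1c(OC)cc(N)cc1Br | intermediate
6 | 1-(4-amino-2,3-dibromo-6-methoxyphenoxy)propan-2-one (not isolated) | CC(=O)COc1c(OC)cc(N)c(Br)c1Br | intermediate
7 | 1-(4-amino-2,3,5-tribromo-6-methoxyphenoxy)propan-2-one | CC(=O)COc1c(OC)c(Br)c(N)c(Br)c1Br | intermediate
8 | 2,3,6-tribromo-5-methoxy-4-(2-oxopropoxy)benzenediazonium hydrogen sulfate (not isolated) | CC(=O)COc1c(OC)c(Br)c([N+]#N)c(Br)c1Br.OS(=O)(=O)[O-] | intermediate
9 | 1-(2,3,5-tribromo-6-methoxyphenoxy)propan-2-one | CC(=O)COc1c(OC)c(Br)cc(Br)c1Br | intermediate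
10 | N,N-dimethylformamide dimethyl acetal | COC(OC)N(C)C | starting material
11 | (3Z)-4-(dimethylamino)-3-(2,3,5-tribromo-6-methoxyphenoxy)but-3-en-2-one (not isolated) | CC(=O)/C(Oc1c(OC)c(Br)cc(Br)c1Br)=C/N(C)C | intermediate
12 | (1Z,4E)-1,5-bis(dimethylamino)-2-(2,3,5-tribromo-6-methoxyphenoxy)penta-1,4-dien-3-one | CN(C)/C=C(Oc1c(OC)c(Br)cc(Br)c1Br)/C(=O)/C=C/N(C)C | intermediate
13 | (1Z,4Z)-1-(dimethylamino)-5-hydroxy-2-(2,3,5-tribromo-6-methoxyphenoxy)penta-1,4-dien-3-one (not isolated) | CN(C)/C=C(Oc1c(OC)c(Br)cc(Br)c1Br)/C(=O)/C=C\O | intermediate
14 | 3-(2,3,5-tribromo-6-methoxyphenoxy)-4H-pyran-4-one | O=C1C=COC=C1Oc1c(OC)c(Br)cc(Br)c1Br | intermediate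
15 | nitromethane | C[N+](=O)[O-] | starting material
16 | (1E,4Z)-1-hydroxy-6-nitro-2-(2,3,5-tribromo-6-methoxyphenoxy)hexa-1,4-dien-3-one (not isolated) | O/C=C(Oc1c(OC)c(Br)cc(Br)c1Br)\C(=O)/C=C\C[N+](=O)[O-] | intermediate
17 | 4-nitro-2-(2,3,5-tribromo-6-methoxyphenoxy)phenol | COc1c(Br)cc(Br)c(Br)c1Oc1cc([N+](=O)[O-])ccc1O | intermediate
18 | 2-bromo-4-nitro-6-(2,3,5-tribromo-6-methoxyphenoxy)phenol | COc1c(Br)cc(Br)c(Br)c1Oc1cc([N+](=O)[O-])cc(Br)c1O | intermediate
19 | 4-amino-2-bromo-6-(2,3,5-tribromo-6-methoxyphenoxy)phenol | COc1c(Br)cc(Br)c(Br)c1Oc1cc(N)cc(Br)c1O | intermediate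
20 | 3-bromo-4-hydroxy-5-(2,3,5-tribromo-6-methoxyphenoxy)benzenediazonium bromide (not isolated) | COc1c(Br)cc(Br)c(Br)c1Oc1cc([N+]#N)cc(Br)c1O.[Br-] | intermediate
21 | 2,4-dibromo-6-(2,3,5-tribromo-6-methoxyphenoxy)phenol | COc1c(Br)cc(Br)c(Br)c1Oc1cc(Br)cc(Br)c1O | target

**Step count and risks**

Total step count: 11. Longest linear sequence: 11 steps (1 to 21); compounds 3, 10 and 15 are bought.

Steps most likely to fail:

Step 8. The alkoxide or the nitronate may open the pyrone without the open-chain enolate closing again on carbon, so that oligomers or products of a second nitronate addition form instead of the arene. In that case ring B would be built from the open-chain ketone without passing through the pyrone. Ketone 9 is condensed with the sodium salt NaC(NO2)(CHO)2 of nitromalonaldehyde in aqueous NaOH/EtOH at 20 °C and the mixture is acidified with HCl. This is the classical double aldol condensation and dehydration of a ketone with two enolisable α-carbons to a 4-nitrophenol. The methylene and methyl carbons of 9 close onto the two formyl carbons, forming C1'–C2' and C4'–C5' in place of the bonds of the key step, and 17 should result directly. This fallback sets out from 9 and returns to the route at 17; steps 6 and 7 fall away, and no compound outside the compound list is made (F0).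

Step 6. The second condensation, at the weakly acidic acetyl methyl of the vinylogous amide, may stall, or long heating may degrade the material, so that the mono-enaminone accumulates. The second one-carbon unit would then be introduced by enolate chemistry. Ketone 9 is treated with 10 (1.5 equiv, toluene, 80 °C) and 11 is isolated. Its acetyl methyl is deprotonated with LiN(SiMe3)2 in THF at −78 °C and formylated with ethyl formate (Claisen condensation) to give 13 as its lithium salt. Acidification with aqueous HCl should close 13 to the pyrone as in step 7. This fallback sets out from 9 and returns to the route at 14; no compound outside the compound list is made (F0).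

Step 11. With the hydroxyl para to the diazonium group, proton loss may give a quinone diazide that accepts an electron from CuBr only sluggishly, so that bromine transfer is outrun by tar formation or hydrodediazoniation. The phenol would then be masked before the amine is generated and the bromine introduced under anhydrous conditions.
- Nitrophenol 18 is converted with chloromethyl methyl ether and i-Pr2NEt in CH2Cl2 into 1-bromo-2-(methoxymethoxy)-5-nitro-3-(2,3,5-tribromo-6-methoxyphenoxy)benzene F1.
- Reduction with Fe powder and NH4Cl in EtOH/H2O should give 3-bromo-4-(methoxymethoxy)-5-(2,3,5-tribromo-6-methoxyphenoxy)aniline F2.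
- Treatment with tert-butyl nitrite and CuBr2 in MeCN (0 °C to 60 °C) generates 3-bromo-4-(methoxymethoxy)-5-(2,3,5-tribromo-6-methoxyphenoxy)benzenediazonium bromide F3, which is not isolated and should pass under the same conditions into 1,5-dibromo-2-(methoxymethoxy)-3-(2,3,5-tribromo-6-methoxyphenoxy)benzene F4.
- Acetal cleavage with HCl in MeOH at 50 °C, which does not touch the aryl methyl ether, should release the target.

This fallback sets out from 18 and returns to the route at 21.

**Further compounds**

F0 | step 8 | none | none
F0 | step 6 | none | none
F1 | step 11 | 1-bromo-2-(methoxymethoxy)-5-nitro-3-(2,3,5-tribromo-6-methoxyphenoxy)benzene | COCOc1c(Br)cc([N+](=O)[O-])cc1Oc1c(OC)c(Br)cc(Br)c1Br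
F2 | step 11 | 3-bromo-4-(methoxymethoxy)-5-(2,3,5-tribromo-6-methoxyphenoxy)aniline | COCOc1c(Br)cc(N)cc1Oc1c(OC)c(Br)cc(Br)c1Br
F3 | step 11 | 3-bromo-4-(methoxymethoxy)-5-(2,3,5-tribromo-6-methoxyphenoxy)benzenediazonium bromide | COCOc1c(Br)cc([N+]#N)cc1Oc1c(OC)c(Br)cc(Br)c1Br.[Br-]
F4 | step 11 | 1,5-dibromo-2-(methoxymethoxy)-3-(2,3,5-tribromo-6-methoxyphenoxy)benzene | COCOc1c(Br)cc(Br)cc1Oc1c(OC)c(Br)cc(Br)c1Br
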